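## Structural features

The target is an isoflavone: benzo ring A is fused along the C4a–C8a bond to the 4-pyranone ring C, and ring C carries aryl ring B at C3. It has no stereocentre and no double bond of configurational consequence, so the problem is one of constitution only. Ring A is hexasubstituted (O1 at C8a, prenyl at C8, OH at C7, prenyl at C6, OH at C5 chelated to the C4 carbonyl, C4 at C4a). Ring B is 1,2,3,4-tetrasubstituted (C3 at C1', OMe at C2', prenyl at C3', OH at C4'). The three 3-methylbut-2-enyl groups are the fragile elements: each lies ortho to a phenolic oxygen and cyclises to a 2,2-dimethylchroman or adds solvent under Brønsted or Lewis acid, and none tolerates hydrogenolysis, halogenation or strong oxidants. The real difficulty is regiochemical: every prenyl group sits on a carbon between two oxygens, four phenolic oxygens must be told apart, and the C4–C4a bond must be made at a carbon flanked by two oxygens without Friedel–Crafts or Hoesch acid. The key step uses the fact that C8a (bearing O1) and C4a (bearing C4) are neighbours in ring A: an aryne across C4a≡C8a can take up the carboxyl oxygen and the acyl carbon of a ring B arylacetic acid in one operation, with the C5 oxygen beside C4a fixing the orientation. Because the three oxygens of ring A stem from a symmetric 1,3,5-triol, the one that becomes the aryne leaving group has to be singled out early.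

## Logic of the disconnections

30 ⇒ 29. The three phenolic O–CH2OCH3 bonds at O5, O7 and O4' are cut. These phenols must be masked through organolithium, fluoride and amide-acetal steps, and a formaldehyde acetal is the one group that stands all of these and leaves without hydrogen, oxidant or strong Lewis acid. Nothing is gained in skeleton; the demand on the forward step is an acetal solvolysis mild enough that no phenol closes onto a neighbouring prenyl group.

29 ⇒ 27. O1–C2 and C2–C3 are cut, which opens ring C and removes the one-carbon unit C2. This leaves an acyclic 2-hydroxy deoxybenzoin. The forward step needs the C8a hydroxyl of 27 to be the only free phenol and the benzylic CH2 to condense with a formamide acetal.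

27 ⇒ 15 + 25. The C8a–O bond and the C4–C4a bond are cut together. The cut falls on two neighbouring ring carbons, divides the molecule into two halves of similar size, each already carrying its prenyl groups, and replaces an acid-mediated acylation by a fluoride-triggered one. The forward step must put oxygen on C8a and acyl on C4a and must transfer the acyl group faster than the aryl anion is protonated. An atom-by-atom check of 15, 25 and 27 finds them mutually consistent: in 15 the silicon-bearing carbon is flanked by an acetal-protected oxygen and the triflate-bearing carbon by a prenyl group, as C4a and C8a require. No structure needs correcting; what needs strengthening is the way to 15.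

15 ⇒ 13 ⇒ 9. The S–O bond of the triflate and the aryl C–Si bond are cut. A secondary carbamate on the oxygen that is to become the leaving group directs lithiation to the only ring C–H left and later comes off under mild base in the flask in which the triflate is made. The demand is ring metalation in preference to metalation of a benzylic prenyl CH2.

9 ⇒ 8 ⇒ 7. The carbamoyl group is removed, then the bond between C2 of the phenol and its prenyl CH2 is cut as a retro-[3,3] shift, leading to a tertiary allyl aryl ether. A plan that reaches 8 by twofold protection of a 2,4-diprenylated free triol was set aside. Such a triol has two kinds of hydroxyl; the less hindered pair would react first and leave free the one oxygen without a vacant ortho carbon. Its own preparation by direct C-alkylation is also unselective. In the plan adopted here the rearrangement that installs the second prenyl group uncovers exactly the hydroxyl that must carry the carbamate, so no selective protection is needed at this stage.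

7 ⇒ 4 + 5. The aryl–CH2 bond at the carbon between the two acetal oxygens is cut. That carbon is the most acidic ring position and is doubly chelated, whereas the tertiary ether oxygen is a poor director. The forward step needs an aryl-metal that attacks 5 at its primary carbon.

4 ⇒ 2 + 3 and 2 ⇒ 1. The aryl O–C bonds are cut. The only unselective operation of the route, twofold etherification of a symmetric triol, is placed on the cheapest material at the very start and marks one oxygen as different from the other two. The forward step needs O-allylation at the tertiary allyl terminus.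

25 ⇒ 24 ⇒ 22. The acid is taken back to the nitrile and the nitrile carbon is cut from the benzylic carbon. This is a one-carbon homologation of an aldehyde that needs neither acid nor any reagent that attacks a trisubstituted alkene.

22 ⇒ 18 + 5. The aryl–CH2 bond at C3' is cut. C3' lies between the methoxy and the acetal oxygen and is the cooperative metalation site. The aldehyde must be masked in the flask during lithiation.

18 ⇒ 17 ⇒ 16. Two O–C bonds are cut. The aldehyde of 16 fixes C1' and makes the two hydroxyls unequal (one chelated, one not), so each can be alkylated in turn.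

## Other disconnections considered

Alternative 1: The cut removes ring A altogether. C5–C6, C7–C8 and C4a–C5 are disconnected, leading to pyranonyl diazomethyl ketone A1 (ring C with ring B attached, the diazoacetyl group on the carbon that becomes C8a) and the prenyl-substituted triisopropylsiloxyalkyne A2. In the forward sense irradiation of A1 would start a Wolff rearrangement, [2+2] addition to A2, 4π ring opening, 6π electrocyclisation onto the pyranone carbon that becomes C4a and tautomerisation to the 5-hydroxy-6-prenyl-7-silyloxy isoflavone A3.
- In its favour: the positions of the C5 hydroxyl, the C6 prenyl group and the C7 oxygen are dictated by the alkyne and not by a hierarchy of directing groups. On positional control within ring A it is the better plan. The cascade is neutral, so on sparing the prenyl groups from acid the two plans are equal.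
- Against it here: A3 has no substituent at C8, so one prenyl group must still be added afterwards. The 4-pyranone chromophore of A1 is itself photoreactive. The ketene stage may be intercepted by the trisubstituted alkenes. Neither A1 nor A2 is close to a commercial material.
- Comparison: structurally it forms three ring bonds and a ring where the chosen step forms two bonds and no ring. Mechanistically it is a pericyclic cascade against a polar aryne insertion. In step economy the chosen plan should be shorter, because both of its partners come from simple aromatics in five and seven steps and all three prenyl groups are in place when the halves are joined.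

Alternative 2: The cut is made at the three aryl–CH2 bonds at C6, C8 and C3', leading to triiodo isoflavone A4 and prenyltributylstannane A5. In the forward sense a zerovalent palladium catalyst with a fluoride additive would couple all three iodides in one operation to give A6, the 7,4'-bis(methoxymethyl) ether of the target.
- In its favour: the acid-labile groups enter last, so the isoflavone core could be made by classical acid chemistry; on keeping the prenyl groups out of most of the synthesis it is the better plan. A6 has two acetals to remove rather than three; the final deprotection problem is otherwise the same, a point on which the plans are equal.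
- Against it here: allyl transfer from tin can occur at either allyl terminus, so each coupling can deliver a 1,1-dimethylallyl group instead of a prenyl group. All three iodides are flanked by two ortho substituents, so transmetalation is slow, protodeiodination competes and three couplings must each go to completion. The C3' iodide lies between two oxygens, where electrophilic iodination would not place it, so A4 needs a directed metalation of its own. Tin residues must be removed.
- Comparison: structurally it forms three bonds, none of them part of the ring skeleton, against two bonds that join the two halves. Mechanistically the uncertainty lies in the regiochemistry of the allyl unit, whereas in the chosen plan each prenyl group is installed by substitution at a primary carbon or by a [3,3] shift and its connectivity is not in doubt. In step count it is comparable or slightly shorter.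

Alternative 3: The cut is the C4a–C8a bond, which opens ring A to the triketo ester A7. In the forward sense a magnesium alkoxide in methanol would generate the carbanion at the future C4a, which attacks the terminal ester carbonyl in a Claisen condensation; ring A closes and aromatises by enolisation to the 2,4,6-trihydroxyphenyl ketone A8.
- In its favour: it mirrors polyketide folding and needs no protecting group on ring A. Ring A of A8 is symmetric, so either ortho hydroxyl would close ring C to the same isoflavone; on freedom from regiochemical doubt in ring closure it is the equal of the chosen plan. It reaches the deoxybenzoin skeleton without any aryne precursor, a point on which it is better.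
- Against it here: A8 carries neither ring A prenyl group. Both would have to be added by direct C-alkylation of a free polyphenol, where O-alkylation, mono- and bis-alkylation and geminal dialkylation with loss of aromaticity compete. A7 is a sensitive poly-β-carbonyl compound that can also close by aldol condensation or lactonise, and its preparation needs polyanion acylation chemistry.
- Comparison: structurally it forms one ring bond and a ring but leaves fewer of the target's substituents in place. Mechanistically both plans avoid acid at the bond-forming stage (equal). In step economy the path to A8 is shorter, but the late double prenylation would cost that advantage, whereas the chosen plan fixes all three prenyl groups before the coupling.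

Key step: step 13

Assumption: carbonate 3 is taken to be a purchasable reagent; it is otherwise one operation from 2-methylbut-3-en-2-ol and di-tert-butyl dicarbonate.

## Route

Step 1
Reactants: 1 phloroglucinol
Product: 2 3,5-bis(methoxymethoxy)phenol
Conditions: MOMCl (2 equiv), i-Pr2NEt, DMF, 0 °C → rt
Reagents that add atoms: chloromethyl methyl ether, COCCl
Why: Phenoxide O-alkylation (Williamson type); with two equivalents the bis-ether is expected as the main component of a statistical set, from which the mono-ether is recycled. This single unselective operation marks the oxygen that becomes C8a–O.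

Step 2
Reactants: 2 3,5-bis(methoxymethoxy)phenol; 3 tert-butyl 2-methylbut-3-en-2-yl carbonate
Product: 4 1,3-bis(methoxymethoxy)-5-[(2-methylbut-3-en-2-yl)oxy]benzene
Conditions: Pd(PPh3)4 (cat.), THF, 0 °C
Reagents that add atoms: none
Why: Tsuji–Trost O-allylation: zerovalent palladium ionises the carbonate to a 1,1-dimethylallyl complex of divalent palladium with loss of CO2, the tert-butoxide formed deprotonates 2, and the phenoxide attacks the more substituted allyl terminus at low temperature to give the tertiary ether as kinetic product.

Step 3
Reactants: 4 1,3-bis(methoxymethoxy)-5-[(2-methylbut-3-en-2-yl)oxy]benzene; 5 prenyl bromide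
Product: 7 1,3-bis(methoxymethoxy)-2-(3-methylbut-2-en-1-yl)-5-[(2-methylbut-3-en-2-yl)oxy]benzene, via aryllithium 6 (not isolated)
Conditions: n-BuLi, TMEDA, THF, −20 °C; CuI (10 mol %), then 5, −78 °C → rt
Reagents that add atoms: none
Why: Directed ortho-metalation at the carbon between the two acetal oxygens (most acidic, doubly chelated; the bulky tertiary ether is a poor director and has no α-hydrogen for a Wittig shift), then copper-catalysed substitution of 5 at its primary carbon.

Step 4
Reactants: 7 1,3-bis(methoxymethoxy)-2-(3-methylbut-2-en-1-yl)-5-[(2-methylbut-3-en-2-yl)oxy]benzene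
Product: 8 3,5-bis(methoxymethoxy)-2,4-bis(3-methylbut-2-en-1-yl)phenol
Conditions: PhMe, 110 °C
Reagents that add atoms: none
Why: Aromatic Claisen rearrangement: the [3,3] shift joins the CH2 terminus of the 1,1-dimethylallyl group to an ortho carbon, so a normal prenyl group results, and enolisation frees the hydroxyl. The two ortho carbons are equivalent, so one product is expected, and the phenol uncovered is the one that must become the triflate.

Step 5
Reactants: 8 3,5-bis(methoxymethoxy)-2,4-bis(3-methylbut-2-en-1-yl)phenol
Product: 9 3,5-bis(methoxymethoxy)-2,4-bis(3-methylbut-2-en-1-yl)phenyl N-(propan-2-yl)carbamate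
Conditions: i-PrNCO, Et3N (cat.), CH2Cl2, rt
Reagents that add atoms: isopropyl isocyanate, CC(C)N=C=O
Why: Amine-catalysed addition of a phenol to an isocyanate; the secondary carbamate is a strong ortho director and can later be removed by mild base.

Step 6
Reactants: 9 3,5-bis(methoxymethoxy)-2,4-bis(3-methylbut-2-en-1-yl)phenyl N-(propan-2-yl)carbamate
Product: 13 3,5-bis(methoxymethoxy)-2,4-bis(3-methylbut-2-en-1-yl)-6-(trimethylsilyl)phenyl N-(propan-2-yl)carbamate, via N-silyl carbamate 10 (not isolated), via lithiated N-silyl carbamate 11 (not isolated), via C-silylated N-silyl carbamate 12 (not isolated)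
Conditions: TBSOTf, TMEDA, Et2O, 0 °C → rt; n-BuLi, TMEDA, −78 °C; TMSCl, −78 °C → rt; aq. NH4Cl
Reagents that add atoms: chlorotrimethylsilane, C[Si](C)(C)Cl
Why: Carbamate-directed ortho-metalation: transient N-silylation blocks N–H deprotonation and isocyanate loss, the only ring C–H left lies between the carbamate and an acetal oxygen and should be lithiated kinetically at −78 °C, and TMSCl traps the aryllithium. The N–Si bond is hydrolysed on work-up.

Step 7
Reactants: 13 3,5-bis(methoxymethoxy)-2,4-bis(3-methylbut-2-en-1-yl)-6-(trimethylsilyl)phenyl N-(propan-2-yl)carbamate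
Product: 15 3,5-bis(methoxymethoxy)-2,4-bis(3-methylbut-2-en-1-yl)-6-(trimethylsilyl)phenyl trifluoromethanesulfonate, via phenol 14 (not isolated)
Conditions: DBU, Et2NH, MeCN, 40 °C; then PhNTf2, rt
Reagents that add atoms: N-phenylbis(trifluoromethanesulfonimide), O=S(=O)(N(c1ccccc1)S(=O)(=O)C(F)(F)F)C(F)(F)F
Why: Base-induced elimination of the N–H carbamate to isopropyl isocyanate (trapped by Et2NH as a urea) releases the phenoxide, which is sulfonylated in the same flask. The mild basic medium should leave the aryl–silicon bond, the acetals and the prenyl groups untouched.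

Step 8
Reactants: 16 2,4-dihydroxybenzaldehyde
Product: 17 2-hydroxy-4-(methoxymethoxy)benzaldehyde
Conditions: MOMCl (1.1 equiv), K2CO3, acetone, rt
Reagents that add atoms: chloromethyl methyl ether, COCCl
Why: Selective O-alkylation of the C4 hydroxyl, which is the more acidic and is not tied up in the hydrogen bond to the aldehyde.

Step 9
Reactants: 17 2-hydroxy-4-(methoxymethoxy)benzaldehyde
Product: 18 2-methoxy-4-(methoxymethoxy)benzaldehyde
Conditions: MeI, K2CO3, DMF, rt
Reagents that add atoms: iodomethane, CI
Why: Williamson methylation of the remaining chelated hydroxyl in a dipolar aprotic solvent.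

Step 10
Reactants: 18 2-methoxy-4-(methoxymethoxy)benzaldehyde; 5 prenyl bromide
Product: 22 2-methoxy-4-(methoxymethoxy)-3-(3-methylbut-2-en-1-yl)benzaldehyde, via amino alkoxide 19 (not isolated), via lithiated amino alkoxide 20 (not isolated), via prenylated amino alkoxide 21 (not isolated)
Conditions: lithium 4-methylpiperazin-1-ide (from 1-methylpiperazine, n-BuLi), THF, −20 °C; n-BuLi, TMEDA, −20 °C; CuBr·SMe2 (cat.), 5 (excess), −78 °C → rt; H2O
Reagents that add atoms: none
Why: In situ protection of the aldehyde as an α-amino alkoxide, then directed ortho-metalation at C3, the site between the methoxy and the acetal oxygen, and copper-catalysed allylation at the primary carbon of 5. The hemiaminal collapses to the aldehyde on aqueous work-up.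

Step 11
Reactants: 22 2-methoxy-4-(methoxymethoxy)-3-(3-methylbut-2-en-1-yl)benzaldehyde
Product: 24 2-[2-methoxy-4-(methoxymethoxy)-3-(3-methylbut-2-en-1-yl)phenyl]acetonitrile, via vinyl formamide 23 (not isolated)
Conditions: TosMIC, t-BuOK, DME, −40 °C; then MeOH, reflux
Reagents that add atoms: p-toluenesulfonylmethyl isocyanide, Cc1ccc(cc1)S(=O)(=O)C[N+]#[C-]
Why: Van Leusen reductive cyanation: the isocyanide anion adds to the aldehyde, the oxazoline opens to the N-(1-tosylvinyl)formamide, and methanolysis removes the formyl group and expels sulfinate to give the homologous nitrile. The sequence is basic throughout, so acetal and alkene are not at risk.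

Step 12
Reactants: 24 2-[2-methoxy-4-(methoxymethoxy)-3-(3-methylbut-2-en-1-yl)phenyl]acetonitrile
Product: 25 2-[2-methoxy-4-(methoxymethoxy)-3-(3-methylbut-2-en-1-yl)phenyl]acetic acid
Conditions: KOH, EtOH/H2O, reflux; then aq. KHSO4 to pH 4, 0 °C
Reagents that add atoms: water, O; potassium hydroxide, [K+].[OH-]
Why: Alkaline nitrile hydrolysis through the primary amide; acetal, methyl ether and prenyl group are stable to hydroxide, and the cold, buffered acidification should spare the acetal.

Step 13
Reactants: 15 3,5-bis(methoxymethoxy)-2,4-bis(3-methylbut-2-en-1-yl)-6-(trimethylsilyl)phenyl trifluoromethanesulfonate; 25 2-[2-methoxy-4-(methoxymethoxy)-3-(3-methylbut-2-en-1-yl)phenyl]acetic acid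
Product: 27 1-[2-hydroxy-4,6-bis(methoxymethoxy)-3,5-bis(3-methylbut-2-en-1-yl)phenyl]-2-[2-methoxy-4-(methoxymethoxy)-3-(3-methylbut-2-en-1-yl)phenyl]ethan-1-one, via aryne 26 (not isolated)
Conditions: 15 (1.3 equiv), CsF (4 equiv), THF, 125 °C (sealed tube)
Reagents that add atoms: none
Why: Fluoride attacks the silicon of 15 and the aryl anion expels triflate to give the C4a≡C8a aryne 26, while CsF turns 25 into its caesium carboxylate. The carboxylate oxygen adds to C8a, the aryl anion formed at C4a attacks the ester carbonyl just created through a four-membered transition state, and collapse of the adduct moves the acyl group from oxygen to carbon and leaves the C8a phenoxide, protonated on work-up. The closest known reaction type is the fluoride-induced insertion of arynes into the C–O bond of carboxylic acids to give ortho-hydroxyaryl ketones, in effect an aryne σ-insertion with an anionic 1,3-acyl shift. No ring is closed and no stereocentre is formed, so there is no mode of closure or stereocontrol element to name. The step needs oxygen on C8a and acyl on C4a: the C5 acetal oxygen next to C4a withdraws inductively, makes C8a the more electrophilic aryne terminus and stabilises the charge developing at C4a, and this bias has to outweigh the steric shielding of C8a by the C8 prenyl group. The acyl shift must also outrun protonation of the aryl anion, which the aprotic solvent, the low solubility of CsF and the intramolecular nature of the shift should secure. The product phenoxide is chelated to the new ketone and flanked by a prenyl group, which should keep it from adding to a second aryne. The medium is neutral to weakly basic, so the three prenyl groups and the three acetals should pass unchanged and only the C8a hydroxyl of 27 is free.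

Step 14
Reactants: 27 1-[2-hydroxy-4,6-bis(methoxymethoxy)-3,5-bis(3-methylbut-2-en-1-yl)phenyl]-2-[2-methoxy-4-(methoxymethoxy)-3-(3-methylbut-2-en-1-yl)phenyl]ethan-1-one
Product: 29 3-[2-methoxy-4-(methoxymethoxy)-3-(3-methylbut-2-en-1-yl)phenyl]-5,7-bis(methoxymethoxy)-6,8-bis(3-methylbut-2-en-1-yl)-4H-chromen-4-one, via enaminone 28 (not isolated)
Conditions: Me2NCH(OMe)2, PhMe, 90 °C
Reagents that add atoms: N,N-dimethylformamide dimethyl acetal, COC(OC)N(C)C
Why: Condensation of the activated benzylic CH2 with the amide acetal gives the enaminone; the single free hydroxyl at C8a then adds to the enamine carbon and dimethylamine is lost (6-endo addition–elimination), closing ring C as in the standard deoxybenzoin route to isoflavones.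

Step 15
Reactants: 29 3-[2-methoxy-4-(methoxymethoxy)-3-(3-methylbut-2-en-1-yl)phenyl]-5,7-bis(methoxymethoxy)-6,8-bis(3-methylbut-2-en-1-yl)-4H-chromen-4-one
Product: 30 5,7-dihydroxy-3-[4-hydroxy-2-methoxy-3-(3-methylbut-2-en-1-yl)phenyl]-6,8-bis(3-methylbut-2-en-1-yl)-4H-chromen-4-one
Conditions: HCl (1 M in MeOH), rt → 40 °C
Reagents that add atoms: none
Why: Acid-catalysed transacetalisation of the three aryl methoxymethyl ethers to dimethoxymethane; the aryl methyl ether is inert, and dilute acid at low temperature is chosen so that acetal cleavage outruns addition of a phenol to a prenyl double bond.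

## Compound list

1 | phloroglucinol (benzene-1,3,5-triol) | Oc1cc(O)cc(O)c1 | starting material
2 | 3,5-bis(methoxymethoxy)phenol | COCOc1cc(O)cc(OCOC)c1 | intermediate
3 | tert-butyl 2-methylbut-3-en-2-yl carbonate | CC(C)(C)OC(=O)OC(C)(C)C=C | starting material
4 | 1,3-bis(methoxymethoxy)-5-[(2-methylbut-3-en-2-yl)oxy]benzene | C=CC(C)(C)Oc1cc(OCOC)cc(OCOC)c1 | intermediate
5 | prenyl bromide (1-bromo-3-methylbut-2-ene) | CC(C)=CCBr | starting material
6 | {2,6-bis(methoxymethoxy)-4-[(2-methylbut-3-en-2-yl)oxy]phenyl}lithium | [Li]c1c(OCOC)cc(OC(C)(C)C=C)cc1OCOC | intermediate (not isolated)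
7 | 1,3-bis(methoxymethoxy)-2-(3-methylbut-2-en-1-yl)-5-[(2-methylbut-3-en-2-yl)oxy]benzene | C=CC(C)(C)Oc1cc(OCOC)c(CC=C(C)C)c(OCOC)c1 | intermediate
8 | 3,5-bis(methoxymethoxy)-2,4-bis(3-methylbut-2-en-1-yl)phenol | Oc1cc(OCOC)c(CC=C(C)C)c(OCOC)c1CC=C(C)C | intermediate
9 | 3,5-bis(methoxymethoxy)-2,4-bis(3-methylbut-2-en-1-yl)phenyl N-(propan-2-yl)carbamate | CC(C)NC(=O)Oc1cc(OCOC)c(CC=C(C)C)c(OCOC)c1CC=C(C)C | intermediate
10 | 3,5-bis(methoxymethoxy)-2,4-bis(3-methylbut-2-en-1-yl)phenyl N-(tert-butyldimethylsilyl)-N-(propan-2-yl)carbamate | CC(C)N(C(=O)Oc1cc(OCOC)c(CC=C(C)C)c(OCOC)c1CC=C(C)C)[Si](C)(C)C(C)(C)C | intermediate (not isolated)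
11 | 2-lithio-3,5-bis(methoxymethoxy)-4,6-bis(3-methylbut-2-en-1-yl)phenyl N-(tert-butyldimethylsilyl)-N-(propan-2-yl)carbamate | CC(C)N(C(=O)Oc1c([Li])c(OCOC)c(CC=C(C)C)c(OCOC)c1CC=C(C)C)[Si](C)(C)C(C)(C)C | intermediate (not isolated)
12 | 3,5-bis(methoxymethoxy)-2,4-bis(3-methylbut-2-en-1-yl)-6-(trimethylsilyl)phenyl N-(tert-butyldimethylsilyl)-N-(propan-2-yl)carbamate | CC(C)N(C(=O)Oc1c([Si](C)(C)C)c(OCOC)c(CC=C(C)C)c(OCOC)c1CC=C(C)C)[Si](C)(C)C(C)(C)C | intermediate (not isolated)
13 | 3,5-bis(methoxymethoxy)-2,4-bis(3-methylbut-2-en-1-yl)-6-(trimethylsilyl)phenyl N-(propan-2-yl)carbamate | CC(C)NC(=O)Oc1c([Si](C)(C)C)c(OCOC)c(CC=C(C)C)c(OCOC)c1CC=C(C)C | intermediate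
14 | 3,5-bis(methoxymethoxy)-2,4-bis(3-methylbut-2-en-1-yl)-6-(trimethylsilyl)phenol | Oc1c([Si](C)(C)C)c(OCOC)c(CC=C(C)C)c(OCOC)c1CC=C(C)C | intermediate (not isolated)
15 | 3,5-bis(methoxymethoxy)-2,4-bis(3-methylbut-2-en-1-yl)-6-(trimethylsilyl)phenyl trifluoromethanesulfonate | C[Si](C)(C)c1c(OCOC)c(CC=C(C)C)c(OCOC)c(CC=C(C)C)c1OS(=O)(=O)C(F)(F)F | intermediate
16 | 2,4-dihydroxybenzaldehyde | O=Cc1ccc(O)cc1O | starting material
17 | 2-hydroxy-4-(methoxymethoxy)benzaldehyde | COCOc1ccc(C=O)c(O)c1 | intermediate
18 | 2-methoxy-4-(methoxymethoxy)benzaldehyde | COCOc1ccc(C=O)c(OC)c1 | intermediate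
19 | lithium [2-methoxy-4-(methoxymethoxy)phenyl](4-methylpiperazin-1-yl)methanolate | [Li]OC(c1ccc(OCOC)cc1OC)N1CCN(C)CC1 | intermediate (not isolated)
20 | lithium [3-lithio-2-methoxy-4-(methoxymethoxy)phenyl](4-methylpiperazin-1-yl)methanolate | [Li]OC(c1ccc(OCOC)c([Li])c1OC)N1CCN(C)CC1 | intermediate (not isolated)
21 | lithium [2-methoxy-4-(methoxymethoxy)-3-(3-methylbut-2-en-1-yl)phenyl](4-methylpiperazin-1-yl)methanolate | [Li]OC(c1ccc(OCOC)c(CC=C(C)C)c1OC)N1CCN(C)CC1 | intermediate (not isolated)
22 | 2-methoxy-4-(methoxymethoxy)-3-(3-methylbut-2-en-1-yl)benzaldehyde | COc1c(C=O)ccc(OCOC)c1CC=C(C)C | intermediate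
23 | N-{2-[2-methoxy-4-(methoxymethoxy)-3-(3-methylbut-2-en-1-yl)phenyl]-1-(4-methylbenzenesulfonyl)ethenyl}formamide (alkene geometry not defined) | COc1c(C=C(NC=O)S(=O)(=O)c2ccc(C)cc2)ccc(OCOC)c1CC=C(C)C | intermediate (not isolated)
24 | 2-[2-methoxy-4-(methoxymethoxy)-3-(3-methylbut-2-en-1-yl)phenyl]acetonitrile | COc1c(CC#N)ccc(OCOC)c1CC=C(C)C | intermediate
25 | 2-[2-methoxy-4-(methoxymethoxy)-3-(3-methylbut-2-en-1-yl)phenyl]acetic acid | COc1c(CC(=O)O)ccc(OCOC)c1CC=C(C)C | intermediate
26 | 3,5-bis(methoxymethoxy)-4,6-bis(3-methylbut-2-en-1-yl)-1,2-didehydrobenzene | COCOC1=C(CC=C(C)C)C(OCOC)=C(CC=C(C)C)C#C1 | intermediate (not isolated)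
27 | 1-[2-hydroxy-4,6-bis(methoxymethoxy)-3,5-bis(3-methylbut-2-en-1-yl)phenyl]-2-[2-methoxy-4-(methoxymethoxy)-3-(3-methylbut-2-en-1-yl)phenyl]ethan-1-one | COc1c(CC(=O)c2c(O)c(CC=C(C)C)c(OCOC)c(CC=C(C)C)c2OCOC)ccc(OCOC)c1CC=C(C)C | intermediate
28 | 3-(dimethylamino)-1-[2-hydroxy-4,6-bis(methoxymethoxy)-3,5-bis(3-methylbut-2-en-1-yl)phenyl]-2-[2-methoxy-4-(methoxymethoxy)-3-(3-methylbut-2-en-1-yl)phenyl]prop-2-en-1-one (alkene geometry not defined) | COc1c(C(=CN(C)C)C(=O)c2c(O)c(CC=C(C)C)c(OCOC)c(CC=C(C)C)c2OCOC)ccc(OCOC)c1CC=C(C)C | intermediate (not isolated)
29 | 3-[2-methoxy-4-(methoxymethoxy)-3-(3-methylbut-2-en-1-yl)phenyl]-5,7-bis(methoxymethoxy)-6,8-bis(3-methylbut-2-en-1-yl)-4H-chromen-4-one | COc1c(-c2coc3c(CC=C(C)C)c(OCOC)c(CC=C(C)C)c(OCOC)c3c2=O)ccc(OCOC)c1CC=C(C)C | intermediate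
30 | 5,7-dihydroxy-3-[4-hydroxy-2-methoxy-3-(3-methylbut-2-en-1-yl)phenyl]-6,8-bis(3-methylbut-2-en-1-yl)-4H-chromen-4-one (CNP0331360.0; no stereocentre) | COc1c(-c2coc3c(CC=C(C)C)c(O)c(CC=C(C)C)c(O)c3c2=O)ccc(O)c1CC=C(C)C | target

## Step count and least certain steps

Total step count: 15. Longest linear sequence: 10 (steps 1–7, then 13–15); the ring B branch (steps 8–12) joins at step 13.

Step 13 (key step). Most likely to go wrong: protonation of the aryl anion before the acyl shift, which would stop at simple O-arylation of the acid. Also possible are attack of the carboxylate at C4a because the C8 prenyl group shields C8a, ene-type capture of the aryne by a prenyl double bond, and arylation of the product phenoxide by excess aryne. Fallback, setting out from 9 and 25 and returning at 27: acid 25 would be condensed with N,O-dimethylhydroxylamine (EDC·HCl, i-Pr2NEt, CH2Cl2) to give the N-methoxy-N-methylamide F1. Carbamate 9 would be N-silylated and lithiated as in step 6 to give 11, which would be acylated with F1 at −78 °C. After aqueous work-up the ortho-acyl carbamate F2 would be treated with DBU and Et2NH in MeCN at 40 °C to release 27. This replaces the aryne by a polar aryllithium acylation and uses the mild carbamate cleavage already in the route.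

Step 2. Most likely to go wrong: drift of the tertiary ether to the linear prenyl ether, or C-allylation of the electron-rich ring, because the allyl palladium complex can re-ionise the product. Fallback, from 2 back to 4: copper-catalysed propargylation with 3-chloro-3-methylbut-1-yne (DBU, CuCl2 cat., MeCN, 0 °C) would give the propargyl ether F3, and semi-hydrogenation (H2, Pd/CaCO3 poisoned with Pb(OAc)2, quinoline, EtOAc) would give 4.

Step 6. Most likely to go wrong: loss of an aryl methoxymethyl ether to the silyl triflate during the N-silylation, or lateral metalation of the prenyl CH2 that lies next to the carbamate followed by carbamoyl migration. Fallback, from 8 back to 14: 8 would be carbamoylated with ClC(O)NEt2 and NaH in THF to give the N,N-diethylcarbamate F4. Ring lithiation under the classical kinetic conditions (s-BuLi, TMEDA, THF, −78 °C) and TMSCl would give the ortho-trimethylsilyl N,N-diethylcarbamate F5. Reductive cleavage with LiAlH4 in THF would give phenol 14, isolated this time and triflated as in the second half of step 7.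

Step 10. Most likely to go wrong: metalation at C5 or C6 instead of C3 because the C2 methoxy group is buttressed by the amino alkoxide, incomplete lithiation, or allylation at the tertiary terminus of 5. Fallback, from 16 back to 22, without organolithium: 16 would be O-allylated at its C4 hydroxyl with 3 (Pd(PPh3)4, THF, 0 °C) to give the 1,1-dimethylallyl ether F6. Heating (PhMe, 110 °C) would shift the allyl unit to C3, the position favoured by bond fixation in the chelated salicylaldehyde, to give the 3-prenyl dihydroxy aldehyde F7. MOMCl and K2CO3 in acetone would give the 4-O-methoxymethyl ether F8, and MeI with K2CO3 in DMF would give 22.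

Step 15. Most likely to go wrong: acid-catalysed addition of a freed phenol (O5, O7 or O4') to the neighbouring prenyl double bond with chroman formation, or addition of methanol to the alkenes, when the most hindered acetal at O7 is slow to leave. Fallback, from 29 back to 30, without Brønsted acid: TMSOTf with 2,2'-bipyridyl in MeCN at 0 °C would convert the three aryl methoxymethyl ethers into the tris(trimethylsilyl) ether F9, and water or K2CO3 (cat.) in MeOH would hydrolyse the silyl ethers to 30.

## Further compounds

F1 | step 13 | N-methoxy-N-methyl-2-[2-methoxy-4-(methoxymethoxy)-3-(3-methylbut-2-en-1-yl)phenyl]acetamide | COc1c(CC(=O)N(C)OC)ccc(OCOC)c1CC=C(C)C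
F2 | step 13 | 2-{2-[2-methoxy-4-(methoxymethoxy)-3-(3-methylbut-2-en-1-yl)phenyl]acetyl}-3,5-bis(methoxymethoxy)-4,6-bis(3-methylbut-2-en-1-yl)phenyl N-(propan-2-yl)carbamate | COc1c(CC(=O)c2c(OC(=O)NC(C)C)c(CC=C(C)C)c(OCOC)c(CC=C(C)C)c2OCOC)ccc(OCOC)c1CC=C(C)C
F3 | step 2 | 1,3-bis(methoxymethoxy)-5-[(2-methylbut-3-yn-2-yl)oxy]benzene | C#CC(C)(C)Oc1cc(OCOC)cc(OCOC)c1
F4 | step 6 | 3,5-bis(methoxymethoxy)-2,4-bis(3-methylbut-2-en-1-yl)phenyl N,N-diethylcarbamate | CCN(CC)C(=O)Oc1cc(OCOC)c(CC=C(C)C)c(OCOC)c1CC=C(C)C
F5 | step 6 | 3,5-bis(methoxymethoxy)-2,4-bis(3-methylbut-2-en-1-yl)-6-(trimethylsilyl)phenyl N,N-diethylcarbamate | CCN(CC)C(=O)Oc1c([Si](C)(C)C)c(OCOC)c(CC=C(C)C)c(OCOC)c1CC=C(C)C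
F6 | step 10 | 2-hydroxy-4-[(2-methylbut-3-en-2-yl)oxy]benzaldehyde | C=CC(C)(C)Oc1ccc(C=O)c(O)c1
F7 | step 10 | 2,4-dihydroxy-3-(3-methylbut-2-en-1-yl)benzaldehyde | O=Cc1ccc(O)c(CC=C(C)C)c1O
F8 | step 10 | 2-hydroxy-4-(methoxymethoxy)-3-(3-methylbut-2-en-1-yl)benzaldehyde | COCOc1ccc(C=O)c(O)c1CC=C(C)C
F9 | step 15 | 3-[2-methoxy-3-(3-methylbut-2-en-1-yl)-4-(trimethylsilyloxy)phenyl]-6,8-bis(3-methylbut-2-en-1-yl)-5,7-bis(trimethylsilyloxy)-4H-chromen-4-one | COc1c(-c2coc3c(CC=C(C)C)c(O[Si](C)(C)C)c(CC=C(C)C)c(O[Si](C)(C)C)c3c2=O)ccc(O[Si](C)(C)C)c1CC=C(C)C
A1 | alternative 1 | 2-(2-diazoacetyl)-5-[2-methoxy-4-(methoxymethoxy)-3-(3-methylbut-2-en-1-yl)phenyl]-4H-pyran-4-one | COc1c(C2=COC(C(=O)C=[N+]=[N-])=CC2=O)ccc(OCOC)c1CC=C(C)C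
A2 | alternative 1 | triisopropyl[(5-methylhex-4-en-1-yn-1-yl)oxy]silane | CC(C)=CCC#CO[Si](C(C)C)(C(C)C)C(C)C
A3 | alternative 1 | 5-hydroxy-3-[2-methoxy-4-(methoxymethoxy)-3-(3-methylbut-2-en-1-yl)phenyl]-6-(3-methylbut-2-en-1-yl)-7-[(triisopropylsilyl)oxy]-4H-chromen-4-one | CC(C)=CCc1c(O[Si](C(C)C)(C(C)C)C(C)C)cc2occ(-c3ccc(OCOC)c(CC=C(C)C)c3OC)c(=O)c2c1O
A4 | alternative 2 | 5-hydroxy-6,8-diiodo-3-[3-iodo-2-methoxy-4-(methoxymethoxy)phenyl]-7-(methoxymethoxy)-4H-chromen-4-one | COCOc1ccc(-c2coc3c(I)c(OCOC)c(I)c(O)c3c2=O)c(OC)c1I
A5 | alternative 2 | tributyl(3-methylbut-2-en-1-yl)stannane | CCCC[Sn](CCCC)(CCCC)CC=C(C)C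
A6 | alternative 2 | 5-hydroxy-3-[2-methoxy-4-(methoxymethoxy)-3-(3-methylbut-2-en-1-yl)phenyl]-7-(methoxymethoxy)-6,8-bis(3-methylbut-2-en-1-yl)-4H-chromen-4-one | COCOc1ccc(-c2coc3c(CC=C(C)C)c(OCOC)c(CC=C(C)C)c(O)c3c2=O)c(OC)c1CC=C(C)C
A7 | alternative 3 | methyl 8-[2-methoxy-4-(methoxymethoxy)-3-(3-methylbut-2-en-1-yl)phenyl]-3,5,7-trioxooctanoate | COC(=O)CC(=O)CC(=O)CC(=O)Cc1ccc(OCOC)c(CC=C(C)C)c1OC
A8 | alternative 3 | 2-[2-methoxy-4-(methoxymethoxy)-3-(3-methylbut-2-en-1-yl)phenyl]-1-(2,4,6-trihydroxyphenyl)ethan-1-one | COc1c(CC(=O)c2c(O)cc(O)cc2O)ccc(OCOC)c1CC=C(C)C
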